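**Plan**
- Numbering used in all names: ring A = C1 (C=O), C2 (C–CH3), C3 (=CH), C4 (CH–O), C5 (fusion CH), C6 (fusion C–CH3), C7 (CH2); ring B = C5, C6, C8, C9, C10 (C(OH)iPr).
- Retrosynthesis: cut the C4–O acyl bond, the C2=C3 unsaturation, the C2–CH3 bond (a C2 ester takes its place), the C10–isopropyl bond (back to a ketone) and the C4–O/C5–H pair (back to a C4=C5 alkene). Ring A is then cut at C6–C7 and C2–C3.
- Enabling feature: in ring A the oxygenated three-carbon piece C2–C1(O)–C7 and the four-carbon piece C3–C4–C5–C6, whose C5–C6 edge belongs to ring B, map onto a 2-siloxyvinyl rhodium carbenoid and a 1-vinylcyclopentene.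
- Forward: ring B is bought as 3-methylcyclopentenone and made into the vinyl diene; ring A closes by cyclopropanation/Cope rearrangement. Then follow C4=C5 hydration, isopropyl addition at C10, C2 methylation and decarboxylation, acylation, desaturation and desilylation.
- Stereochemistry: C6 from the chiral dirhodium catalyst, relayed through the cyclopropane and the boat Cope transition state; C4 and C5 from hydroboration anti to the C6 methyl; C10 from nucleophile approach anti to that methyl.

Key step: step 6

Remark 1: the facial sense of Rh2(S-PTAD)4, dirhodium tetrakis[(S)-(1-adamantyl)(N-phthalimido)acetate], with this carbenoid is assumed to equal that of Rh2(R-DOSP)4 with monosubstituted alkenes, giving the (1R,2S)-divinylcyclopropane; if the first run shows the opposite sense, Rh2(R-PTAD)4 is used with no other change.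
Remark 2: locants and descriptors in the bicyclo[5.3.0]decane names follow the numbering above (C5 and C6 are the fusion atoms); compounds drawn without a C2 descriptor are carried as C2 epimer (or enol) mixtures, since C2 becomes sp2 in step 14.

**Step 1**
Reactants: 1 3-methylcyclopent-2-en-1-one
Product: 3 2-bromo-3-methylcyclopent-2-en-1-one, via dibromo ketone 2 (not isolated)
Conditions: Br2, CH2Cl2, 0 °C; then Et3N, 0 °C to rt
Reagents that add atoms: bromine, BrBr
Why: Bromination–dehydrobromination (bromine addition to the enone, then amine-induced E1cB loss of HBr) is the standard route to 2-bromocycloalk-2-enones; no stereocentre remains.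

**Step 2**
Reactants: 3 2-bromo-3-methylcyclopent-2-en-1-one
Product: 4 6-bromo-7-methyl-1,4-dioxaspiro[4.4]non-6-ene
Conditions: HOCH2CH2OH, TsOH·H2O (cat.), benzene, reflux, Dean–Stark
Reagents that add atoms: ethylene glycol, OCCO
Why: Acid-catalysed ketalisation with azeotropic removal of water; the α-bromine should hold the double bond in its conjugated position.

**Step 3**
Reactants: 4 6-bromo-7-methyl-1,4-dioxaspiro[4.4]non-6-ene; 5 potassium vinyltrifluoroborate
Product: 6 6-ethenyl-7-methyl-1,4-dioxaspiro[4.4]non-6-ene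
Conditions: PdCl2(dppf) (5 mol %), Cs2CO3, THF/H2O 9:1, 80 °C
Reagents that add atoms: none
Why: Suzuki–Miyaura coupling of an alkenyl bromide with a vinyltrifluoroborate under aqueous carbonate should tolerate the ketal and give the 2-substituted butadiene.

**Step 4**
Reactants: 7 methyl acetoacetate
Product: 8 methyl 2-diazo-3-oxobutanoate
Conditions: p-ABSA, Et3N, MeCN, 0 °C to rt
Reagents that add atoms: 4-acetamidobenzenesulfonyl azide (p-ABSA), CC(=O)Nc1ccc(cc1)S(=O)(=O)N=[N+]=[N-]
Why: Regitz diazo transfer from a sulfonyl azide to the doubly activated methylene of a β-keto ester.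

**Step 5**
Reactants: 8 methyl 2-diazo-3-oxobutanoate
Product: 9 methyl 3-(tert-butyldimethylsilyloxy)-2-diazobut-3-enoate
Conditions: TBSOTf, Et3N, CH2Cl2, 0 °C; used at once
Reagents that add atoms: tert-butyldimethylsilyl triflate, CC(C)(C)[Si](C)(C)OS(=O)(=O)C(F)(F)F
Why: Soft enolisation and O-silylation of the acetyl group by silyl triflate and amine gives the 2-siloxyvinyl diazoacetate, and the diazo group survives these non-acidic conditions.

**Step 6**
Reactants: 6 6-ethenyl-7-methyl-1,4-dioxaspiro[4.4]non-6-ene; 9 methyl 3-(tert-butyldimethylsilyloxy)-2-diazobut-3-enoate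
Product: 11 methyl (6R)-1-(tert-butyldimethylsilyloxy)-10,10-(ethylenedioxy)-6-methylbicyclo[5.3.0]deca-1,4-diene-2-carboxylate, via cis-divinylcyclopropane 10 (not isolated)
Conditions: Rh2(S-PTAD)4 (1 mol %), hexanes, −25 °C, slow addition of 9 (1.5 equiv); then toluene, 90 °C
Reagents that add atoms: none
Why: The dirhodium carboxylate converts 9 into a donor/acceptor (siloxyvinyl/ester) carbenoid that cyclopropanates the terminal vinyl group of 6 (bonds C2–C3 and C2–C4) to give cis-divinylcyclopropane 10, and warming drives the Cope [3,3] shift that forms C6–C7 and breaks C2–C4. The closest known reaction type is the tandem cyclopropanation/Cope rearrangement (formal (4+3) cycloaddition) of vinyldiazoacetates with 1,3-dienes under chiral dirhodium carboxylates; the adamantylglycinate catalyst is chosen because prolinate catalysts lose selectivity with 2-siloxyvinyl carbenoids. Ring A closes by a concerted pericyclic ring expansion of the cyclopropane through a boat transition state with both vinyl arms over the three-membered ring. The only new stereocentre of 11, quaternary C6, is fixed by the catalyst-set configuration at the cyclopropane CH (C4), because in the boat geometry C7 can reach only one face of C6. The step needs site selectivity for the vinyl group over the tetrasubstituted ring alkene (secured by sterics), cis-divinyl geometry (secured by the preference of donor/acceptor carbenoids to place the ester trans to the alkene substituent) and enantioface selectivity (secured by the catalyst). The C6 methyl points inward in the boat and slows the shift, hence the heating after the cyclopropanation.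

**Step 7**
Reactants: 11 methyl (6R)-1-(tert-butyldimethylsilyloxy)-10,10-(ethylenedioxy)-6-methylbicyclo[5.3.0]deca-1,4-diene-2-carboxylate
Product: 13 methyl (4S,5S,6R)-1-(tert-butyldimethylsilyloxy)-10,10-(ethylenedioxy)-4-hydroxy-6-methylbicyclo[5.3.0]dec-1-ene-2-carboxylate, via C4 alkylborane 12 (not isolated)
Conditions: BH3·THF (1.3 equiv), THF, 0 °C to rt; then NaBO3·4H2O, THF/H2O, rt
Reagents that add atoms: sodium perborate, [Na+].[Na+].O[B-]1(O)OO[B-](O)(O)OO1; borane–tetrahydrofuran, B.C1CCOC1 (its boron stays only in 12)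
Why: Hydroboration–oxidation of the trisubstituted C4=C5 alkene puts boron on the less substituted C4 and hydrogen on C5 by syn addition from the face opposite the pseudoaxial C6 methyl, which sets the trans ring fusion and the C4 hydroxyl syn to H5 in one operation, while the tetrasubstituted, ester-deactivated siloxy enoate and the ketal should not react and perborate is a mild enough oxidant to spare them.

**Step 8**
Reactants: 13 methyl (4S,5S,6R)-1-(tert-butyldimethylsilyloxy)-10,10-(ethylenedioxy)-4-hydroxy-6-methylbicyclo[5.3.0]dec-1-ene-2-carboxylate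
Product: 14 methyl (4S,5S,6R)-4-hydroxy-6-methyl-1,10-dioxobicyclo[5.3.0]decane-2-carboxylate
Conditions: 1 M HCl, THF, 0 °C to rt
Reagents that add atoms: water, O
Why: Aqueous acid hydrolysis cleaves the dioxolane and the silyl enol ether together, unmasking the C10 ketone and the β-keto ester; the mild conditions are chosen to avoid C5 enolisation and dehydration of the β-hydroxy ketone.

**Step 9**
Reactants: 14 methyl (4S,5S,6R)-4-hydroxy-6-methyl-1,10-dioxobicyclo[5.3.0]decane-2-carboxylate
Product: 16 methyl (4S,5S,6R,10R)-4,10-dihydroxy-6-methyl-1-oxo-10-(propan-2-yl)bicyclo[5.3.0]decane-2-carboxylate, via sodium enolate 15 (not isolated)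
Conditions: NaH (1.0 equiv), THF, 0 °C; then iPrMgCl/CeCl3 (4 equiv), THF, −78 to −20 °C; aq. NH4Cl
Reagents that add atoms: isopropylmagnesium chloride, CC(C)[Mg]Cl; sodium hydride, [Na+].[H-] (its sodium stays only in 15)
Why: The β-keto ester is protected in the flask as its enolate, so the weakly basic organocerium reagent (1,2-addition of a Grignard reagent transmetallated to CeCl3) adds only to the C10 ketone; attack from the H5 face, away from the pseudoaxial C6 methyl and the C4 branch, should place the new hydroxyl syn to the methyl.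

**Step 10**
Reactants: 16 methyl (4S,5S,6R,10R)-4,10-dihydroxy-6-methyl-1-oxo-10-(propan-2-yl)bicyclo[5.3.0]decane-2-carboxylate
Product: 17 methyl (4S,5S,6R,10R)-4,10-dihydroxy-2,6-dimethyl-1-oxo-10-(propan-2-yl)bicyclo[5.3.0]decane-2-carboxylate
Conditions: K2CO3, MeI, acetone, rt
Reagents that add atoms: iodomethane, CI
Why: C-Alkylation of the β-keto ester enolate with iodomethane under weak base, which leaves the alcohols untouched; the new C2 centre forms as an epimer mixture that does not matter.

**Step 11**
Reactants: 17 methyl (4S,5S,6R,10R)-4,10-dihydroxy-2,6-dimethyl-1-oxo-10-(propan-2-yl)bicyclo[5.3.0]decane-2-carboxylate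
Product: 18 (4S,5S,6R,10R)-4,10-dihydroxy-2,6-dimethyl-10-(propan-2-yl)bicyclo[5.3.0]decan-1-one
Conditions: LiCl, H2O (2 equiv), DMSO, 140 °C
Reagents that add atoms: none
Why: Krapcho dealkoxycarbonylation, in which chloride attacks the ester methyl group and the β-keto carboxylate loses CO2 under neutral conditions; the temperature is kept below that at which DMSO dehydrates tertiary alcohols.

**Step 12**
Reactants: 19 p-coumaric acid
Product: 21 (E)-3-[4-(tert-butyldimethylsilyloxy)phenyl]prop-2-enoic acid, via bis-silyl derivative 20 (not isolated)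
Conditions: TBSCl (2.4 equiv), imidazole, DMF, rt; then AcOH, THF/H2O, rt
Reagents that add atoms: tert-butyldimethylsilyl chloride, CC(C)(C)[Si](C)(C)Cl
Why: Exhaustive silylation followed by selective hydrolysis of the far more labile silyl ester leaves the phenol masked, so the acid cannot self-condense in the next step.

**Step 13**
Reactants: 18 (4S,5S,6R,10R)-4,10-dihydroxy-2,6-dimethyl-10-(propan-2-yl)bicyclo[5.3.0]decan-1-one; 21 (E)-3-[4-(tert-butyldimethylsilyloxy)phenyl]prop-2-enoic acid
Product: 22 (4S,5S,6R,10R)-10-hydroxy-2,6-dimethyl-1-oxo-10-(propan-2-yl)bicyclo[5.3.0]decan-4-yl (E)-3-[4-(tert-butyldimethylsilyloxy)phenyl]prop-2-enoate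
Conditions: DCC, DMAP (cat.), CH2Cl2, 0 °C to rt
Reagents that add atoms: none
Why: Steglich esterification (carbodiimide activation, DMAP acyl transfer) acylates the secondary C4 hydroxyl with retention, the tertiary C10 hydroxyl being too hindered to compete.

**Step 14**
Reactants: 22 (4S,5S,6R,10R)-10-hydroxy-2,6-dimethyl-1-oxo-10-(propan-2-yl)bicyclo[5.3.0]decan-4-yl (E)-3-[4-(tert-butyldimethylsilyloxy)phenyl]prop-2-enoate
Product: 24 (4S,5S,6R,10R)-2,6-dimethyl-1-oxo-10-(propan-2-yl)-10-(trimethylsilyloxy)bicyclo[5.3.0]dec-2-en-4-yl (E)-3-[4-(tert-butyldimethylsilyloxy)phenyl]prop-2-enoate, via bis-trimethylsilyl enol ether 23 (not isolated)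
Conditions: TMSCl, NaI, Et3N, MeCN, rt; then Pd(OAc)2 (1.1 equiv), MeCN, rt
Reagents that add atoms: chlorotrimethylsilane, C[Si](C)(C)Cl
Why: Saegusa–Ito oxidation: iodotrimethylsilane made in the flask gives the thermodynamic, more substituted silyl enol ether (and silylates the tertiary alcohol), and Pd(OAc)2 then effects β-hydride elimination into the ring toward C3; any enol ether formed toward C7 is unproductive because C6 carries no hydrogen.

**Step 15**
Reactants: 24 (4S,5S,6R,10R)-2,6-dimethyl-1-oxo-10-(propan-2-yl)-10-(trimethylsilyloxy)bicyclo[5.3.0]dec-2-en-4-yl (E)-3-[4-(tert-butyldimethylsilyloxy)phenyl]prop-2-enoate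
Product: 25 (4S,5S,6R,10R)-10-hydroxy-2,6-dimethyl-1-oxo-10-(propan-2-yl)bicyclo[5.3.0]dec-2-en-4-yl (E)-3-(4-hydroxyphenyl)prop-2-enoate (CNP0310968.1)
Conditions: TBAF, AcOH, THF, 0 °C
Reagents that add atoms: none
Why: Buffered fluoride desilylation removes the aryl silyl ether and the tertiary trimethylsilyl ether without base-induced damage to the γ-acyloxy enone.

**Compound list**
1 | 3-methylcyclopent-2-en-1-one | CC1=CC(=O)CC1 | starting material
2 | 2,3-dibromo-3-methylcyclopentan-1-one (racemic) | CC1(Br)CCC(=O)C1Br | intermediate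
3 | 2-bromo-3-methylcyclopent-2-en-1-one | CC1=C(Br)C(=O)CC1 | intermediate
4 | 6-bromo-7-methyl-1,4-dioxaspiro[4.4]non-6-ene | CC1=C(Br)C2(CC1)OCCO2 | intermediate
5 | potassium vinyltrifluoroborate | [K+].C=C[B-](F)(F)F | starting material
6 | 6-ethenyl-7-methyl-1,4-dioxaspiro[4.4]non-6-ene | C=CC1=C(C)CCC12OCCO2 | intermediate
7 | methyl acetoacetate | COC(=O)CC(C)=O | starting material
8 | methyl 2-diazo-3-oxobutanoate | COC(=O)C(=[N+]=[N-])C(C)=O | intermediate
9 | methyl 3-(tert-butyldimethylsilyloxy)-2-diazobut-3-enoate | COC(=O)C(=[N+]=[N-])C(=C)O[Si](C)(C)C(C)(C)C | intermediate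
10 | methyl (1R,2S)-1-[1-(tert-butyldimethylsilyloxy)ethenyl]-2-(7-methyl-1,4-dioxaspiro[4.4]non-6-en-6-yl)cyclopropane-1-carboxylate (siloxyvinyl and cyclopentenyl arms cis) | COC(=O)[C@]1(C(=C)O[Si](C)(C)C(C)(C)C)C[C@H]1C1=C(C)CCC12OCCO2 | intermediate
11 | methyl (6R)-1-(tert-butyldimethylsilyloxy)-10,10-(ethylenedioxy)-6-methylbicyclo[5.3.0]deca-1,4-diene-2-carboxylate | COC(=O)C1=C(O[Si](C)(C)C(C)(C)C)C[C@@]2(C)CCC3(OCCO3)C2=CC1 | intermediate
12 | C4 alkylborane of 11: BH2 on C4 and H on C5, added syn on the face opposite the C6 methyl | COC(=O)C1=C(O[Si](C)(C)C(C)(C)C)C[C@@]2(C)CCC3(OCCO3)[C@@H]2[C@@H](B)C1 | intermediate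
13 | methyl (4S,5S,6R)-1-(tert-butyldimethylsilyloxy)-10,10-(ethylenedioxy)-4-hydroxy-6-methylbicyclo[5.3.0]dec-1-ene-2-carboxylate (trans-fused, 4-OH syn to H5) | COC(=O)C1=C(O[Si](C)(C)C(C)(C)C)C[C@@]2(C)CCC3(OCCO3)[C@@H]2[C@@H](O)C1 | intermediate
14 | methyl (4S,5S,6R)-4-hydroxy-6-methyl-1,10-dioxobicyclo[5.3.0]decane-2-carboxylate | COC(=O)C1C(=O)C[C@@]2(C)CCC(=O)[C@@H]2[C@@H](O)C1 | intermediate
15 | sodium enolate of 14 (C1–O−, C1=C2) | COC(=O)C1=C([O-])C[C@@]2(C)CCC(=O)[C@@H]2[C@@H](O)C1.[Na+] | intermediate
16 | methyl (4S,5S,6R,10R)-4,10-dihydroxy-6-methyl-1-oxo-10-(propan-2-yl)bicyclo[5.3.0]decane-2-carboxylate (10-OH syn to the C6 methyl) | COC(=O)C1C(=O)C[C@@]2(C)CC[C@@](O)(C(C)C)[C@@H]2[C@@H](O)C1 | intermediate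
17 | methyl (4S,5S,6R,10R)-4,10-dihydroxy-2,6-dimethyl-1-oxo-10-(propan-2-yl)bicyclo[5.3.0]decane-2-carboxylate | COC(=O)C1(C)C(=O)C[C@@]2(C)CC[C@@](O)(C(C)C)[C@@H]2[C@@H](O)C1 | intermediate
18 | (4S,5S,6R,10R)-4,10-dihydroxy-2,6-dimethyl-10-(propan-2-yl)bicyclo[5.3.0]decan-1-one | CC1C(=O)C[C@@]2(C)CC[C@@](O)(C(C)C)[C@@H]2[C@@H](O)C1 | intermediate
19 | p-coumaric acid | OC(=O)/C=C/c1ccc(O)cc1 | starting material
20 | tert-butyldimethylsilyl (E)-3-[4-(tert-butyldimethylsilyloxy)phenyl]prop-2-enoate | CC(C)(C)[Si](C)(C)OC(=O)/C=C/c1ccc(O[Si](C)(C)C(C)(C)C)cc1 | intermediate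
21 | (E)-3-[4-(tert-butyldimethylsilyloxy)phenyl]prop-2-enoic acid | OC(=O)/C=C/c1ccc(O[Si](C)(C)C(C)(C)C)cc1 | intermediate
22 | (4S,5S,6R,10R)-10-hydroxy-2,6-dimethyl-1-oxo-10-(propan-2-yl)bicyclo[5.3.0]decan-4-yl (E)-3-[4-(tert-butyldimethylsilyloxy)phenyl]prop-2-enoate | CC1C(=O)C[C@@]2(C)CC[C@@](O)(C(C)C)[C@@H]2[C@@H](OC(=O)/C=C/c3ccc(O[Si](C)(C)C(C)(C)C)cc3)C1 | intermediate
23 | (4S,5S,6R,10R)-2,6-dimethyl-10-(propan-2-yl)-1,10-bis(trimethylsilyloxy)bicyclo[5.3.0]dec-1-en-4-yl (E)-3-[4-(tert-butyldimethylsilyloxy)phenyl]prop-2-enoate | CC1=C(O[Si](C)(C)C)C[C@@]2(C)CC[C@@](O[Si](C)(C)C)(C(C)C)[C@@H]2[C@@H](OC(=O)/C=C/c3ccc(O[Si](C)(C)C(C)(C)C)cc3)C1 | intermediate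
24 | (4S,5S,6R,10R)-2,6-dimethyl-1-oxo-10-(propan-2-yl)-10-(trimethylsilyloxy)bicyclo[5.3.0]dec-2-en-4-yl (E)-3-[4-(tert-butyldimethylsilyloxy)phenyl]prop-2-enoate | CC1=C[C@H](OC(=O)/C=C/c2ccc(O[Si](C)(C)C(C)(C)C)cc2)[C@@H]2[C@](C)(CC[C@@]2(O[Si](C)(C)C)C(C)C)CC1=O | intermediate
25 | (4S,5S,6R,10R)-10-hydroxy-2,6-dimethyl-1-oxo-10-(propan-2-yl)bicyclo[5.3.0]dec-2-en-4-yl (E)-3-(4-hydroxyphenyl)prop-2-enoate, CNP0310968.1 | CC1=C[C@H](OC(=O)/C=C/c2ccc(O)cc2)[C@@H]2[C@](C)(CC[C@@]2(O)C(C)C)CC1=O | target

**Step count and risks**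
Total: 15 steps. Longest linear sequence: 12 steps (steps 1–3, 6–11, 13–15) from 3-methylcyclopent-2-en-1-one.

Step 6. The fully substituted diene terminus may erode enantioface selection in the cyclopropanation, or the cyclopropane may persist or isomerise instead of rearranging. The fallback sets out from 6 and 9: the reaction would be run with the achiral, more robust Rh2(OPiv)4 in refluxing hexanes and then heated in xylene, accepting the racemic cis-divinylcyclopropane F1 and from it the racemic cycloheptadiene F2. Preparative chromatography of F2 on a chiral stationary phase (supercritical CO2/2-propanol) would come back to the route at 11, so that C6 rests on resolution and no longer on the catalyst.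

Step 7. Borane may attack the siloxy enoate (conjugate or ester reduction) or add from the methyl-bearing face and give the cis-fused isomer. The fallback sets out from 11: aqueous HCl in THF would cleave the allylic ketal and the silyl enol ether to the enone β-keto ester F3. Copper-catalysed conjugate borylation (CuSO4, 4-picoline, B2pin2, water/toluene) should deliver boron to C4 from the face away from the C6 methyl and give the β-boryl ketone F4. Its C5 centre, now α to the C10 ketone, would be equilibrated with DBU toward the trans ring fusion, which is expected to be the more stable arrangement. Oxidation of the C–B bond with NaBO3·4H2O, with retention, comes back to the route at 14.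

Step 9. Enolisation and β-hydride transfer from the isopropyl reagent may outpace addition at the congested ketone. The fallback sets out from 14 and passes through the sodium enolate 15: isopropenylmagnesium bromide/CeCl3, a smaller sp2 nucleophile that cannot act as a hydride donor, would give the isopropenyl carbinol F5 with the C10 hydroxyl syn to the C6 methyl. Hydrogenation of its 1,1-disubstituted alkene (H2, PtO2, EtOAc), the only C=C bond present at that stage, comes back to the route at 16.

**Further compounds**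
F1 | step 6 | racemic cis-divinylcyclopropane (racemate of 10) | COC(=O)C1(C(=C)O[Si](C)(C)C(C)(C)C)CC1C1=C(C)CCC12OCCO2
F2 | step 6 | racemic cycloheptadiene (racemate of 11) | COC(=O)C1=C(O[Si](C)(C)C(C)(C)C)CC2(C)CCC3(OCCO3)C2=CC1
F3 | step 7 | methyl (6R)-6-methyl-1,10-dioxobicyclo[5.3.0]dec-4-ene-2-carboxylate | COC(=O)C1C(=O)C[C@@]2(C)CCC(=O)C2=CC1
F4 | step 7 | methyl 6-methyl-1,10-dioxo-4-(4,4,5,5-tetramethyl-1,3,2-dioxaborolan-2-yl)bicyclo[5.3.0]decane-2-carboxylate, trans-fused, boryl group syn to H5 | COC(=O)C1C(=O)C[C@@]2(C)CCC(=O)[C@@H]2[C@@H](B3OC(C)(C)C(C)(C)O3)C1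
F5 | step 9 | methyl 4,10-dihydroxy-6-methyl-1-oxo-10-(prop-1-en-2-yl)bicyclo[5.3.0]decane-2-carboxylate, ring configuration as in 16, 10-OH syn to the C6 methyl | COC(=O)C1C(=O)C[C@@]2(C)CC[C@@](O)(C(C)=C)[C@@H]2[C@@H](O)C1
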